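**Retrosynthetic overview** (locants are the cyclodeca[b]furan numbering of the target)
1. The ten-membered carbocycle is opened at C8–C9: an intramolecular boron aldol of a C7 methyl ketone onto a C9 aldehyde closes it as the last ring.
2. The C9 aldehyde comes from a primary nitro group (Nef). The cis-fused α-methylene-γ-butyrolactone (C3a–C11a bond, first ring formed) comes from a chiral Brønsted acid-catalysed allylboration–lactonisation of a 2-carbomethoxy allylboronate with a β-methyl-γ-nitro aldehyde.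
3. The allylboronate (C4 angelate, C6 tertiary acetate, C7 ketone) comes from angeloylation and copper-catalysed SN2' borylation of a vinyl epoxide, itself made by chiral sulfonium-ylide epoxidation of a β-acetoxy aldehyde with methyl 2-(bromomethyl)acrylate.
4. The β-acetoxy aldehyde comes from an organocatalytic acetaldehyde/biacetyl aldol (first stereocentre, C6); the nitro aldehyde comes from an organocatalytic nitromethane/crotonaldehyde Michael addition (C10).

Assumption: the absolute sense of induction of each chiral catalyst or reagent other than the diarylprolinol of step 1, whose enantiomer is chosen by trial, is assigned by analogy with its closest published use; all are available in both enantiomeric forms, so a reversed sense is corrected by using the antipode.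

**Route**

Step 1
Reactants: 1 butane-2,3-dione; 2 acetaldehyde
Product: 4 (3S)-3-hydroxy-5,5-dimethoxy-3-methylpentan-2-one, via aldol aldehyde 3 (not isolated)
Conditions: α,α-bis[3,5-bis(trifluoromethyl)phenyl]prolinol (10 mol %, used as whichever enantiomer delivers the 3S aldol), 1 (3 equiv), NMP, 4 °C, 48 h; then HC(OMe)3, p-TsOH·H2O (cat.), MeOH, 0 °C to rt
Reagents that add atoms: trimethyl orthoformate, COC(OC)OC
Why: Proposed new method: an enamine cross-aldol of acetaldehyde onto an unactivated vicinal diketone, in which the diarylprolinol condenses selectively with the aldehyde, its carbinol OH hydrogen-bonds the dicarbonyl and the enamine adds to the Si face of one of the two equivalent carbonyls to set C6 (3S), the adduct being trapped as its acetal before retro-aldol or dehydration can occur; the closest known reaction type is the diarylprolinol-catalysed cross-aldol of acetaldehyde with activated ketones (isatins, trifluoromethyl ketones, α-keto esters).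

Step 2
Reactants: 4 (3S)-3-hydroxy-5,5-dimethoxy-3-methylpentan-2-one
Product: 5 (3S)-5,5-dimethoxy-3-methyl-2-oxopentan-3-yl acetate
Conditions: Ac2O, Et3N, DMAP (0.3 equiv), CH2Cl2, rt, 24 h
Reagents that add atoms: acetic anhydride, CC(=O)OC(C)=O
Why: DMAP-catalysed (Steglich-type) acylation of the tertiary α-ketol installs the C6 acetate of the target at the stage where the aldehyde is still masked, so no stereocentre is touched and β-elimination is impossible.

Step 3
Reactants: 5 (3S)-5,5-dimethoxy-3-methyl-2-oxopentan-3-yl acetate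
Product: 6 (3S)-3-methyl-2,5-dioxopentan-3-yl acetate
Conditions: Amberlyst-15, acetone/H2O (10:1), rt; used crude
Reagents that add atoms: water, O
Why: Acid-catalysed acetal hydrolysis releases the β-acetoxy aldehyde under non-basic conditions, which avoids E1cB loss of acetate, and the quaternary C6 centre cannot epimerise.

Step 4
Reactants: 6 (3S)-3-methyl-2,5-dioxopentan-3-yl acetate; 7 methyl 2-(bromomethyl)prop-2-enoate
Product: 10 methyl 2-[(2R,3R)-3-[(2S)-2-(acetyloxy)-2-methyl-3-oxobutyl]oxiran-2-yl]prop-2-enoate, via sulfonium bromide 8 (not isolated), via sulfonium ylide 9 (not isolated)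
Conditions: (2S,5S)-2,5-dimethylthiolane (1.1 equiv), 7, MeCN, rt, 12 h; then 6, Cs2CO3, MeCN, −30 to 0 °C; sulfide recovered, C4 epimer removed by chromatography
Reagents that add atoms: none
Why: Asymmetric sulfonium-ylide epoxidation (Corey–Chaykovsky type with a C2-symmetric chiral thiolane) in which the 2-substituted allyl ylide adds to the aldehyde faster than it deprotonates it and the anti-betaine closes to the trans vinyl epoxide, reagent control fixing C4 as R (the C3a epoxide centre is erased in step 5).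

Step 5
Reactants: 10 methyl 2-[(2R,3R)-3-[(2S)-2-(acetyloxy)-2-methyl-3-oxobutyl]oxiran-2-yl]prop-2-enoate
Product: 11 methyl (2E,4R,6S)-6-(acetyloxy)-4-hydroxy-6-methyl-7-oxo-2-[(4,4,5,5-tetramethyl-1,3,2-dioxaborolan-2-yl)methyl]oct-2-enoate
Conditions: B2pin2 (1.1 equiv), CuCl (5 mol %), Xantphos (5 mol %), NaOt-Bu (10 mol %), MeOH (2 equiv), THF, 0 °C
Reagents that add atoms: bis(pinacolato)diboron, CC1(C)OB(OC1(C)C)B1OC(C)(C)C(C)(C)O1
Why: Copper-catalysed conjugate borylation of the acrylate followed by β-alkoxide elimination (a formal SN2' borylation of a vinyl epoxide) leaves the C4–O bond untouched (4R) and, as in SN2' reactions of Baylis–Hillman acetates of esters, places C4 cis to the CH2B carbon and trans to the ester (2E).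

Step 6
Reactants: 11 methyl (2E,4R,6S)-6-(acetyloxy)-4-hydroxy-6-methyl-7-oxo-2-[(4,4,5,5-tetramethyl-1,3,2-dioxaborolan-2-yl)methyl]oct-2-enoate; 12 (2Z)-2-methylbut-2-enoic acid (angelic acid)
Product: 14 methyl (2E,4R,6S)-6-(acetyloxy)-6-methyl-4-{[(2Z)-2-methylbut-2-enoyl]oxy}-7-oxo-2-[(4,4,5,5-tetramethyl-1,3,2-dioxaborolan-2-yl)methyl]oct-2-enoate, via mixed anhydride 13 (not isolated)
Conditions: 12, 2,4,6-trichlorobenzoyl chloride, Et3N, toluene, rt, 2 h; then 11, toluene, 75 °C, 12 h
Reagents that add atoms: none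
Why: Yamaguchi-type mixed-anhydride esterification run without DMAP is the established way to make angelates without Z to E isomerisation to the tiglate, it acylates the secondary C4 hydroxyl with retention, and the ester-deactivated allylboronate survives the heating.

Step 7
Reactants: 15 (2E)-but-2-enal (crotonaldehyde); 16 nitromethane
Product: 17 (3S)-3-methyl-4-nitrobutanal
Conditions: (R)-α,α-diphenylprolinol trimethylsilyl ether (10 mol %), PhCO2H (20 mol %), 16 (3 equiv), MeOH, rt
Reagents that add atoms: none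
Why: Iminium-catalysed Michael addition of nitromethane (Hayashi–Jørgensen catalyst), in which the nitronate adds to the face of the E-iminium ion opposite the diarylsilyloxymethyl group and sets C10 (3S).

Step 8
Reactants: 14 methyl (2E,4R,6S)-6-(acetyloxy)-6-methyl-4-{[(2Z)-2-methylbut-2-enoyl]oxy}-7-oxo-2-[(4,4,5,5-tetramethyl-1,3,2-dioxaborolan-2-yl)methyl]oct-2-enoate; 17 (3S)-3-methyl-4-nitrobutanal
Product: 19 (1R,3S)-3-(acetyloxy)-3-methyl-1-[(2S,3S)-4-methylidene-2-[(2S)-2-methyl-3-nitropropyl]-5-oxooxolan-3-yl]-4-oxopentyl (2Z)-2-methylbut-2-enoate, via borate adduct 18 (not isolated)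
Conditions: (R)-3,3'-bis(2,4,6-triisopropylphenyl)-BINOL N-triflylphosphoramide (10 mol %), 17 (3 equiv), 4 Å MS, toluene, −20 °C to rt, 48 h; then p-TsOH·H2O (20 mol %), rt
Reagents that add atoms: none
Why: Proposed new method: a chiral Brønsted acid-catalysed allylboration–lactonisation of a γ-substituted 2-carbomethoxy allylboronate, in which the strong chiral acid hydrogen-bonds a boronate oxygen and so restores the Lewis acidity lost to the ester, and the reaction runs through a closed chair transition state where the C4 substituent cis to CH2B is axial (syn adduct, hence the cis lactone) and the aldehyde Re face demanded by the catalyst coincides with attack on the allyl face anti to C5 with the angelate outside and H inside (C3a S, C11a S), the borate then lactonising under acid; the closest known reaction types are the chiral phosphoric acid-catalysed allylboration of aldehydes (Antilla) and the triflic acid-catalysed addition of 2-alkoxycarbonyl allylboronates with lactonisation (Hall).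

Step 9
Reactants: 19 (1R,3S)-3-(acetyloxy)-3-methyl-1-[(2S,3S)-4-methylidene-2-[(2S)-2-methyl-3-nitropropyl]-5-oxooxolan-3-yl]-4-oxopentyl (2Z)-2-methylbut-2-enoate
Product: 20 (1R,3S)-3-(acetyloxy)-3-methyl-1-[(2S,3S)-4-methylidene-2-[(2S)-2-methyl-3-oxopropyl]-5-oxooxolan-3-yl]-4-oxopentyl (2Z)-2-methylbut-2-enoate
Conditions: aq. TiCl3 (6 equiv), NH4OAc buffer (pH 6), THF/H2O, 0 °C to rt; used at once
Reagents that add atoms: water, O
Why: McMurry's buffered TiCl3 variant of the Nef reaction reduces the primary nitro group to the N–H imine, which hydrolyses to the aldehyde near neutral pH, so the esters, the α-methylene lactone and the now α-positioned C10 stereocentre are preserved.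

Step 10
Reactants: 20 (1R,3S)-3-(acetyloxy)-3-methyl-1-[(2S,3S)-4-methylidene-2-[(2S)-2-methyl-3-oxopropyl]-5-oxooxolan-3-yl]-4-oxopentyl (2Z)-2-methylbut-2-enoate
Product: 22 (3aS,4R,6S,9R,10S,11aS)-6-(acetyloxy)-9-hydroxy-6,10-dimethyl-3-methylidene-2,7-dioxododecahydrocyclodeca[b]furan-4-yl (2Z)-2-methylbut-2-enoate (CNP0141210.3), via boron enolate 21 (not isolated)
Conditions: Bu2BOTf (1.2 equiv), i-Pr2NEt (1.5 equiv), CH2Cl2, −78 °C, slow addition of 20 (final 0.002 M), −78 to −40 °C; then pH 7 buffer/MeOH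
Reagents that add atoms: none
Why: Intramolecular boron aldol reaction under kinetic control, in which the methyl ketone has only one enolisable position (C6 is quaternary), the enol borinate adds to the tethered aldehyde through a closed Zimmerman–Traxler transition state to give a chelated aldolate that cannot revert, and C9 (R) is set by macrocyclic control with the C10 methyl pseudo-equatorial, which is the least certain stereochemical element of the route.

**Compound list**
1 | butane-2,3-dione | CC(=O)C(C)=O | starting material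
2 | acetaldehyde | CC=O | starting material
3 | (3S)-3-hydroxy-3-methyl-4-oxopentanal | CC(=O)[C@@](C)(O)CC=O | intermediate
4 | (3S)-3-hydroxy-5,5-dimethoxy-3-methylpentan-2-one | CC(=O)[C@@](C)(O)CC(OC)OC | intermediate
5 | (3S)-5,5-dimethoxy-3-methyl-2-oxopentan-3-yl acetate | CC(=O)[C@@](C)(OC(C)=O)CC(OC)OC | intermediate
6 | (3S)-3-methyl-2,5-dioxopentan-3-yl acetate | CC(=O)[C@@](C)(OC(C)=O)CC=O | intermediate
7 | methyl 2-(bromomethyl)prop-2-enoate | C=C(CBr)C(=O)OC | starting material
8 | (2S,5S)-1-[2-(methoxycarbonyl)prop-2-en-1-yl]-2,5-dimethylthiolan-1-ium bromide | C[C@H]1CC[C@H](C)[S+]1CC(=C)C(=O)OC.[Br-] | intermediate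
9 | 2-(methoxycarbonyl)-1-[(2S,5S)-2,5-dimethylthiolan-1-ium-1-yl]prop-2-en-1-ide | C[C@H]1CC[C@H](C)[S+]1[CH-]C(=C)C(=O)OC | intermediate
10 | methyl 2-[(2R,3R)-3-[(2S)-2-(acetyloxy)-2-methyl-3-oxobutyl]oxiran-2-yl]prop-2-enoate | CC(=O)[C@@](C)(OC(C)=O)C[C@H]1O[C@@H]1C(=C)C(=O)OC | intermediate
11 | methyl (2E,4R,6S)-6-(acetyloxy)-4-hydroxy-6-methyl-7-oxo-2-[(4,4,5,5-tetramethyl-1,3,2-dioxaborolan-2-yl)methyl]oct-2-enoate | CC(=O)[C@@](C)(OC(C)=O)C[C@@H](O)/C=C(/C(=O)OC)CB1OC(C)(C)C(C)(C)O1 | intermediate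
12 | (2Z)-2-methylbut-2-enoic acid (angelic acid) | C/C=C(/C)C(=O)O | starting material
13 | (2Z)-2-methylbut-2-enoic 2,4,6-trichlorobenzoic anhydride | C/C=C(/C)C(=O)OC(=O)c1c(Cl)cc(Cl)cc1Cl | intermediate
14 | methyl (2E,4R,6S)-6-(acetyloxy)-6-methyl-4-{[(2Z)-2-methylbut-2-enoyl]oxy}-7-oxo-2-[(4,4,5,5-tetramethyl-1,3,2-dioxaborolan-2-yl)methyl]oct-2-enoate | CC(=O)[C@@](C)(OC(C)=O)C[C@@H](OC(=O)/C(C)=C\C)/C=C(/C(=O)OC)CB1OC(C)(C)C(C)(C)O1 | intermediate
15 | (2E)-but-2-enal | C/C=C/C=O | starting material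
16 | nitromethane | C[N+](=O)[O-] | starting material
17 | (3S)-3-methyl-4-nitrobutanal | O=CC[C@H](C)C[N+](=O)[O-] | intermediate
18 | methyl (3S,4S,6S)-3-[(1R,3S)-3-(acetyloxy)-3-methyl-1-{[(2Z)-2-methylbut-2-enoyl]oxy}-4-oxopentyl]-6-methyl-2-methylidene-7-nitro-4-[(4,4,5,5-tetramethyl-1,3,2-dioxaborolan-2-yl)oxy]heptanoate | C=C(C(=O)OC)[C@@H]([C@H](C[C@H](C)C[N+](=O)[O-])OB1OC(C)(C)C(C)(C)O1)[C@H](OC(=O)/C(C)=C\C)C[C@](C)(OC(C)=O)C(C)=O | intermediate
19 | (1R,3S)-3-(acetyloxy)-3-methyl-1-[(2S,3S)-4-methylidene-2-[(2S)-2-methyl-3-nitropropyl]-5-oxooxolan-3-yl]-4-oxopentyl (2Z)-2-methylbut-2-enoate | C=C1C(=O)O[C@@H](C[C@H](C)C[N+](=O)[O-])[C@H]1[C@H](OC(=O)/C(C)=C\C)C[C@](C)(OC(C)=O)C(C)=O | intermediate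
20 | (1R,3S)-3-(acetyloxy)-3-methyl-1-[(2S,3S)-4-methylidene-2-[(2S)-2-methyl-3-oxopropyl]-5-oxooxolan-3-yl]-4-oxopentyl (2Z)-2-methylbut-2-enoate | C=C1C(=O)O[C@@H](C[C@H](C)C=O)[C@H]1[C@H](OC(=O)/C(C)=C\C)C[C@](C)(OC(C)=O)C(C)=O | intermediate
21 | (1R,3S)-3-(acetyloxy)-4-[(dibutylboranyl)oxy]-3-methyl-1-[(2S,3S)-4-methylidene-2-[(2S)-2-methyl-3-oxopropyl]-5-oxooxolan-3-yl]pent-4-en-1-yl (2Z)-2-methylbut-2-enoate | C=C1C(=O)O[C@@H](C[C@H](C)C=O)[C@H]1[C@H](OC(=O)/C(C)=C\C)C[C@](C)(OC(C)=O)C(=C)OB(CCCC)CCCC | intermediate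
22 | (3aS,4R,6S,9R,10S,11aS)-6-(acetyloxy)-9-hydroxy-6,10-dimethyl-3-methylidene-2,7-dioxododecahydrocyclodeca[b]furan-4-yl (2Z)-2-methylbut-2-enoate | C=C1C(=O)O[C@H]2C[C@H](C)[C@H](O)CC(=O)[C@@](C)(OC(C)=O)C[C@@H](OC(=O)/C(C)=C\C)[C@@H]12 | target

**Step count**
Total: 10 steps. Longest linear sequence: 9 steps (steps 1–6, then 8–10); step 7 makes the second fragment in one step.

**Three steps most likely to fail**

Step 10 (macrocyclic boron aldol). The ten-membered ring is strained, oligomerisation and enolisation of the C10 aldehyde compete, and the C9 configuration rests on macrocyclic control alone. The fallback reverses the order of the two ring-forming bonds so that C9 is set by an intermolecular, reagent-controlled aldol; it sets out from 17 and 14 and comes back to the route at 22. Aldehyde 17 is converted with HC(OMe)3/p-TsOH/MeOH into (2S)-4,4-dimethoxy-2-methyl-1-nitrobutane F6, and an ozonolytic Nef reaction (NaOMe, MeOH; O3, −78 °C; Me2S) gives (2S)-4,4-dimethoxy-2-methylbutanal F7. The methyl ketone of 14 is enolised with (−)-Ipc2BCl/Et3N (Paterson aldol, Re-face addition) and added to F7 at −78 °C to give methyl (2E,4R,6S,9R,10S)-6-(acetyloxy)-9-hydroxy-12,12-dimethoxy-6,10-dimethyl-4-{[(2Z)-2-methylbut-2-enoyl]oxy}-7-oxo-2-[(4,4,5,5-tetramethyl-1,3,2-dioxaborolan-2-yl)methyl]dodec-2-enoate F8. TBSOTf/2,6-lutidine gives its 9-O-tert-butyldimethylsilyl ether F9, and LiBF4 in wet MeCN cleaves the acetal to the 12-oxo aldehyde F10. Thermal intramolecular allylboration at high dilution (toluene, 90 °C, 0.002 M; then p-TsOH) closes the carbocycle and the lactone to the 9-O-tert-butyldimethylsilyl ether of the target F11, and HF·pyridine gives 22.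

Step 8 (proposed new allylboration–lactonisation). The ester-deactivated boronate may not be activated enough by a chiral acid, the C7 ketone could be allylated intramolecularly, and the allylic angelate could be lost by 1,4-elimination. The fallback is the known indium Barbier route to cis α-methylene-γ-butyrolactones from 2-(bromomethyl)alk-2-enoates; it sets out from 14 and comes back to the route at 19. Oxidation of the C–B bond (NaBO3·4H2O, THF/H2O, 0 °C) gives methyl (2E,4R,6S)-6-(acetyloxy)-2-(hydroxymethyl)-6-methyl-4-{[(2Z)-2-methylbut-2-enoyl]oxy}-7-oxooct-2-enoate F4. Appel bromination (CBr4, PPh3, CH2Cl2, 0 °C) gives methyl (2Z,4R,6S)-6-(acetyloxy)-2-(bromomethyl)-6-methyl-4-{[(2Z)-2-methylbut-2-enoyl]oxy}-7-oxooct-2-enoate F5. Indium metal (In powder) in THF/H2O at rt with 17, followed by p-TsOH, gives the syn adduct and hence cis lactone 19 under substrate control from C4.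

Step 1 (proposed new acetaldehyde/diketone aldol). Biacetyl may self-condense through its own enamine, acetaldehyde may self-condense, and the two small carbonyl substituents may give modest enantioselectivity. The fallback is the known copper-bis(oxazoline) Mukaiyama aldol of vicinal diketones; it sets out from 1 and comes back to the route at 6, so steps 2 and 3 are not needed. Compound 1 and 1-(tert-butylsulfanyl)-1-(trimethylsilyloxy)ethene (C=C(O[Si](C)(C)C)SC(C)(C)C) react with [Cu((S,S)-t-Bu-box)](OTf)2 (a divalent copper complex, 10 mol %) in THF at −78 °C to give S-tert-butyl (3S)-3-methyl-4-oxo-3-[(trimethylsilyl)oxy]pentanethioate F1. Dilute HCl in THF gives S-tert-butyl (3S)-3-hydroxy-3-methyl-4-oxopentanethioate F2, and Ac2O/Et3N/DMAP gives S-tert-butyl (3S)-3-(acetyloxy)-3-methyl-4-oxopentanethioate F3. Fukuyama reduction (Et3SiH, 10% Pd/C, acetone, rt) then gives aldehyde 6.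

**Further compounds**
F1 | step 1 | S-tert-butyl (3S)-3-methyl-4-oxo-3-[(trimethylsilyl)oxy]pentanethioate | CC(=O)[C@@](C)(O[Si](C)(C)C)CC(=O)SC(C)(C)C
F2 | step 1 | S-tert-butyl (3S)-3-hydroxy-3-methyl-4-oxopentanethioate | CC(=O)[C@@](C)(O)CC(=O)SC(C)(C)C
F3 | step 1 | S-tert-butyl (3S)-3-(acetyloxy)-3-methyl-4-oxopentanethioate | CC(=O)[C@@](C)(OC(C)=O)CC(=O)SC(C)(C)C
F4 | step 8 | methyl (2E,4R,6S)-6-(acetyloxy)-2-(hydroxymethyl)-6-methyl-4-{[(2Z)-2-methylbut-2-enoyl]oxy}-7-oxooct-2-enoate | CC(=O)[C@@](C)(OC(C)=O)C[C@@H](OC(=O)/C(C)=C\C)/C=C(/C(=O)OC)CO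
F5 | step 8 | methyl (2Z,4R,6S)-6-(acetyloxy)-2-(bromomethyl)-6-methyl-4-{[(2Z)-2-methylbut-2-enoyl]oxy}-7-oxooct-2-enoate | CC(=O)[C@@](C)(OC(C)=O)C[C@@H](OC(=O)/C(C)=C\C)/C=C(/C(=O)OC)CBr
F6 | step 10 | (2S)-4,4-dimethoxy-2-methyl-1-nitrobutane | COC(C[C@H](C)C[N+](=O)[O-])OC
F7 | step 10 | (2S)-4,4-dimethoxy-2-methylbutanal | COC(C[C@H](C)C=O)OC
F8 | step 10 | methyl (2E,4R,6S,9R,10S)-6-(acetyloxy)-9-hydroxy-12,12-dimethoxy-6,10-dimethyl-4-{[(2Z)-2-methylbut-2-enoyl]oxy}-7-oxo-2-[(4,4,5,5-tetramethyl-1,3,2-dioxaborolan-2-yl)methyl]dodec-2-enoate | COC(OC)C[C@H](C)[C@H](O)CC(=O)[C@@](C)(OC(C)=O)C[C@@H](OC(=O)/C(C)=C\C)/C=C(/C(=O)OC)CB1OC(C)(C)C(C)(C)O1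
F9 | step 10 | methyl (2E,4R,6S,9R,10S)-6-(acetyloxy)-9-[(tert-butyldimethylsilyl)oxy]-12,12-dimethoxy-6,10-dimethyl-4-{[(2Z)-2-methylbut-2-enoyl]oxy}-7-oxo-2-[(4,4,5,5-tetramethyl-1,3,2-dioxaborolan-2-yl)methyl]dodec-2-enoate | COC(OC)C[C@H](C)[C@H](O[Si](C)(C)C(C)(C)C)CC(=O)[C@@](C)(OC(C)=O)C[C@@H](OC(=O)/C(C)=C\C)/C=C(/C(=O)OC)CB1OC(C)(C)C(C)(C)O1
F10 | step 10 | methyl (2E,4R,6S,9R,10S)-6-(acetyloxy)-9-[(tert-butyldimethylsilyl)oxy]-6,10-dimethyl-4-{[(2Z)-2-methylbut-2-enoyl]oxy}-7,12-dioxo-2-[(4,4,5,5-tetramethyl-1,3,2-dioxaborolan-2-yl)methyl]dodec-2-enoate | O=CC[C@H](C)[C@H](O[Si](C)(C)C(C)(C)C)CC(=O)[C@@](C)(OC(C)=O)C[C@@H](OC(=O)/C(C)=C\C)/C=C(/C(=O)OC)CB1OC(C)(C)C(C)(C)O1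
F11 | step 10 | (3aS,4R,6S,9R,10S,11aS)-6-(acetyloxy)-9-[(tert-butyldimethylsilyl)oxy]-6,10-dimethyl-3-methylidene-2,7-dioxododecahydrocyclodeca[b]furan-4-yl (2Z)-2-methylbut-2-enoate | C=C1C(=O)O[C@H]2C[C@H](C)[C@H](O[Si](C)(C)C(C)(C)C)CC(=O)[C@@](C)(OC(C)=O)C[C@@H](OC(=O)/C(C)=C\C)[C@@H]12
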